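**Plan**
1. Last cut: the enoate bond between the ester carbonyl carbon and the α-vinyl CH. This gives the hemioxalate of the terpene alcohol (an alkoxycarbonyl-radical precursor) and 3,4-diacetoxystyrene.
2. Enabling feature, arene side: the free CH2 terminus of a vinyl group conjugated to the 3,4-dioxygenated benzene ring accepts the radical. The adduct passes through a benzylic radical and cation that loses H+ to give the E-alkene.
3. Enabling feature, terpene side: the O–C(=O)• unit on ring carbon C1 can reach the ring alkene C2=C3 only by 4-exo or 5-endo closure. It can reach the exocyclic methylene only through a 7- or 8-membered ring.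
4. Terpene alcohol: cut C2–CH3 (enol triflate coupling) and C1–O (Rubottom oxidation) back to a 4,4-disubstituted cyclohexenone. Then cut its C2=C3 (aldol), then the bond between the two quaternary carbons (thio-Claisen).
5. Forward order: the cyclopentene is made first. A valinol-derived bicyclic thiolactam serves as a temporary ring. The [3,3] shift joins the halves and creates the exocyclic methylene, the lactam ring is opened and re-closed as the cyclohexenone, then O and CH3 are added, then the ester chain.
6. Stereochemistry: the valinol enantiomer fixes the face of the [3,3] shift (ring C5) and the chair transition state fixes cyclopentane C1′. Epoxidation anti to the axial C5 methyl fixes carbinol C1. The E-alkene comes from the elimination.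

Key step: step 18

Assumption: in 11 the allyl group is taken to migrate across the face of the ketene N,S-acetal anti to the angular C8a methyl group. The enantiomer of valinol 6 is chosen so that the (6R) product 12 is formed.

Step 1
Reactants: 1 ethyl 2-oxocyclopentane-1-carboxylate
Product: 2 ethyl 2-(trifluoromethylsulfonyloxy)cyclopent-1-ene-1-carboxylate
Conditions: NaH, Et2O, 0 °C; Tf2O, 0 °C
Reagents that add atoms: triflic anhydride O=S(=O)(OS(=O)(=O)C(F)(F)F)C(F)(F)F
Why: O-sulfonylation of the sodium enolate of a β-keto ester (enol triflate formation), with the alkene geometry fixed by the ring.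

Step 2
Reactants: 2 ethyl 2-(trifluoromethylsulfonyloxy)cyclopent-1-ene-1-carboxylate
Product: 3 ethyl 2-methylcyclopent-1-ene-1-carboxylate
Conditions: MeMgBr, Fe(acac)3 (cat.), THF/NMP, −30 °C
Reagents that add atoms: methylmagnesium bromide C[Mg]Br
Why: Iron-catalysed Kumada-type cross-coupling of an enol triflate is much faster at low temperature than attack of the Grignard reagent on the ester.

Step 3
Reactants: 3 ethyl 2-methylcyclopent-1-ene-1-carboxylate
Product: 4 (2-methylcyclopent-1-en-1-yl)methanol
Conditions: DIBAL-H (2.2 equiv), CH2Cl2, −78 °C; aqueous work-up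
Reagents that add atoms: none
Why: 1,2-Reduction of an α,β-unsaturated ester with DIBAL-H gives the allylic alcohol without conjugate reduction.

Step 4
Reactants: 4 (2-methylcyclopent-1-en-1-yl)methanol
Product: 5 1-(bromomethyl)-2-methylcyclopent-1-ene
Conditions: PBr3 (0.4 equiv), Et2O, −10 °C; used crude
Reagents that add atoms: phosphorus tribromide BrP(Br)Br
Why: SN2 bromination of a primary allylic alcohol with PBr3, with cold handling and direct use to limit allylic scrambling of the labile bromide.

Step 5
Reactants: 6 2-amino-3-methylbutan-1-ol (valinol, whose enantiomer is selected to give 12 in step 8); 7 5-oxohexanoic acid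
Product: 8 cis-8a-methyl-3-(propan-2-yl)hexahydro-5H-[1,3]oxazolo[3,2-a]pyridin-5-one
Conditions: toluene, reflux, Dean–Stark trap
Reagents that add atoms: none
Why: Cyclodehydration of an amino alcohol with a δ-keto acid (bicyclic lactam formation) is reversible at the N,O-acetal carbon, so C8a should settle with the angular methyl cis to the isopropyl group.

Step 6
Reactants: 8 bicyclic lactam
Product: 9 3,8a-cis-6,8a-dimethyl-3-(propan-2-yl)hexahydro-5H-[1,3]oxazolo[3,2-a]pyridin-5-one (both C6 epimers)
Conditions: LDA, THF, −78 °C; MeI
Reagents that add atoms: iodomethane CI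
Why: Lactam enolate alkylation; the new C6 centre becomes sp2 again in step 8, so the epimer mixture is used as such.

Step 7
Reactants: 9 6-methyl lactam
Product: 10 3,8a-cis-6,8a-dimethyl-3-(propan-2-yl)hexahydro-5H-[1,3]oxazolo[3,2-a]pyridine-5-thione (both C6 epimers)
Conditions: Lawesson's reagent (0.55 equiv), toluene, 90 °C
Reagents that add atoms: Lawesson's reagent COc1ccc(cc1)P1(=S)SP(=S)(S1)c1ccc(OC)cc1
Why: Thionation of a tertiary lactam with Lawesson's reagent leaves the N,O-acetal intact under neutral conditions.

Step 8
Reactants: 10 thiolactam; 5 1-(bromomethyl)-2-methylcyclopent-1-ene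
Product: 12 (6R)-3,8a-cis-6,8a-dimethyl-6-[(1S)-1-methyl-2-methylidenecyclopentyl]-3-(propan-2-yl)hexahydro-5H-[1,3]oxazolo[3,2-a]pyridine-5-thione, via ketene N,S-acetal 11 (not isolated)
Conditions: LDA, THF, −78 to 0 °C; 5, −78 °C to rt; then reflux
Reagents that add atoms: none
Why: S-Allylation of the lithium thioenolate and thio-Claisen [3,3] rearrangement of 11, driven by re-formation of the thioamide, should form the bond between the two quaternary carbons and the exocyclic methylene at once: migration on the face anti to the pseudoaxial angular C8a methyl sets C6, and a chair transition state, in which the ring-fixed alkene geometries (S cis to the C6 methyl, CH2S cis to the cyclopentene methyl) hold the two methyl groups anti, sets C1′.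

Step 9
Reactants: 12 rearranged thiolactam
Product: 15 (2R)-2-methyl-2-[(1S)-1-methyl-2-methylidenecyclopentyl]-5-oxohexanal, via S-methyl thioiminium triflate 13 (not isolated), via N,S-acetal 14 (not isolated)
Conditions: MeOTf, CH2Cl2, 0 °C to rt; LiBHEt3 (1.0 equiv), THF, −78 °C; then 1 M aq Bu4NH2PO4, EtOH, reflux
Reagents that add atoms: water O; methyl triflate COS(=O)(=O)C(F)(F)F (its CH3 stays only in 13 and 14)
Why: Thioamide-to-aldehyde reduction by S-methylation, addition of a single hydride equivalent to 13 (so the aldehyde oxidation level cannot be passed) and buffered hydrolysis of both aminal carbons of 14, which also releases the auxiliary and the masked methyl ketone without touching the quaternary centres.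

Step 10
Reactants: 15 keto aldehyde
Product: 16 (4S)-4-methyl-4-[(1S)-1-methyl-2-methylidenecyclopentyl]cyclohex-2-en-1-one
Conditions: KOH (cat.), EtOH, rt to 50 °C
Reagents that add atoms: none
Why: Intramolecular aldol condensation: the aldehyde cannot enolise and only the CH3 of the methyl ketone can close a six-membered ring, so a single enone should form.

Step 11
Reactants: 16 enone
Product: 18 triethyl({(4S)-4-methyl-4-[(1S)-1-methyl-2-methylidenecyclopentyl]cyclohex-1-en-1-yl}oxy)silane, via lithium enolate 17 (not isolated)
Conditions: L-Selectride, THF, −78 °C; TESCl, Et3N, −78 to 0 °C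
Reagents that add atoms: chlorotriethylsilane CC[Si](Cl)(CC)CC
Why: Conjugate hydride addition (1,4-reduction with a bulky trialkylborohydride) to the β-unsubstituted enone gives enolate 17 with the double bond fixed between C1 and C2, and O-silylation keeps this regiochemistry.

Step 12
Reactants: 18 triethylsilyl enol ether
Product: 20 (2S,4S)-4-methyl-4-[(1S)-1-methyl-2-methylidenecyclopentyl]-2-(triethylsilyloxy)cyclohexan-1-one, via silyloxy epoxide 19 (not isolated)
Conditions: mCPBA (1.0 equiv), NaHCO3, hexane/CH2Cl2, −20 °C
Reagents that add atoms: mCPBA O=C(OO)c1cccc(Cl)c1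
Why: Rubottom oxidation: the electron-rich silyl enol ether is epoxidised faster than the hindered 1,1-disubstituted alkene and on the face anti to the pseudoaxial C4 methyl (the bulky cyclopentyl group stays equatorial), and 1,4-silyl migration in 19 gives the equatorial silyloxy ketone, which sets the carbinol centre cis to the cyclopentyl group.

Step 13
Reactants: 20 α-silyloxy ketone
Product: 21 (4S,6S)-4-methyl-4-[(1S)-1-methyl-2-methylidenecyclopentyl]-6-(triethylsilyloxy)cyclohex-1-en-1-yl trifluoromethanesulfonate
Conditions: KHMDS, THF, −78 °C; N-(5-chloropyridin-2-yl)triflimide, −78 °C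
Reagents that add atoms: N-(5-chloropyridin-2-yl)bis(trifluoromethanesulfonimide) O=S(=O)(N(c1ccc(Cl)cn1)S(=O)(=O)C(F)(F)F)C(F)(F)F
Why: Kinetic deprotonation at the unhindered C6 methylene rather than at the oxygen-bearing C2 methine, followed by O-triflation of the enolate, places the future ring alkene.

Step 14
Reactants: 21 enol triflate
Product: 22 triethyl({(1S,5S)-2,5-dimethyl-5-[(1S)-1-methyl-2-methylidenecyclopentyl]cyclohex-2-en-1-yl}oxy)silane
Conditions: MeMgBr, Fe(acac)3 (cat.), THF/NMP, −30 °C
Reagents that add atoms: methylmagnesium bromide C[Mg]Br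
Why: Iron-catalysed Kumada-type methylation of the enol triflate is fast at low temperature and leaves the silyl ether, the allylic C–O bond and all stereocentres alone.

Step 15
Reactants: 22 silyl ether
Product: 23 (1S,5S)-2,5-dimethyl-5-[(1S)-1-methyl-2-methylidenecyclopentyl]cyclohex-2-en-1-ol
Conditions: TBAF, THF, 0 °C
Reagents that add atoms: none
Why: Fluoride cleavage of a triethylsilyl ether is neutral enough for the allylic alcohol and the exocyclic methylene.

Step 16
Reactants: 23 allylic alcohol
Product: 25 2-({(1S,5S)-2,5-dimethyl-5-[(1S)-1-methyl-2-methylidenecyclopentyl]cyclohex-2-en-1-yl}oxy)-2-oxoacetic acid, via chlorooxoacetate 24 (not isolated)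
Conditions: (COCl)2 (3 equiv), 2,6-lutidine, Et2O, −20 to 0 °C; then H2O, 0 °C; used at once
Reagents that add atoms: oxalyl chloride O=C(Cl)C(=O)Cl; water O
Why: Acylation of the alcohol by excess oxalyl chloride (buffered so that no free HCl meets the alkenes) and hydrolysis of acid chloride 24 give the hemioxalate with retention at C1, since the C1–O bond is never broken.

Step 17
Reactants: 26 3,4-dihydroxybenzaldehyde
Product: 28 4-ethenylbenzene-1,2-diyl diacetate (3,4-diacetoxystyrene), via dipotassium 4-ethenylbenzene-1,2-diolate 27 (not isolated)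
Conditions: Ph3PCH3Br, KOt-Bu (3.3 equiv), THF, 0 °C to rt; then Ac2O, 0 °C
Reagents that add atoms: methyltriphenylphosphonium bromide C[P+](c1ccccc1)(c1ccccc1)c1ccccc1.[Br-]; acetic anhydride CC(=O)OC(C)=O
Why: Wittig methylenation of the bis-phenoxide aldehyde with acetylation in the same flask, so that the easily oxidised and polymerised free vinylcatechol is never isolated.

Step 18
Reactants: 25 hemioxalic acid; 28 3,4-diacetoxystyrene
Product: 31 (1S,5S)-2,5-dimethyl-5-[(1S)-1-methyl-2-methylidenecyclopentyl]cyclohex-2-en-1-yl (E)-3-(3,4-diacetoxyphenyl)prop-2-enoate, via alkoxycarbonyl radical 29 (not isolated), via benzylic cation 30 (not isolated)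
Conditions: undivided cell, graphite anode, Pt cathode, constant current 5 mA cm−2, 2.5 F mol−1, 28 (3 equiv, about 1 M), 2,4,6-collidine (1 equiv), n-Bu4NPF6, MeCN, 0 °C
Reagents that add atoms: none
Why: Proposed new method: the collidinium carboxylate of 25 is oxidised at the anode (expected near +1.3 V vs SCE, well below the two isolated alkenes and the acetoxy-deactivated styrene), loses CO2 and gives σ-radical 29, which adds to the unsubstituted CH2 terminus of 28; the benzylic radical so formed is oxidised at once to cation 30 (radical-polar crossover), collidine removes the acidified proton next to the new ester, and protons are reduced to H2 at the cathode. The closest known reaction types are the anodic Kolbe-type generation of alkoxycarbonyl radicals from hemioxalates with addition to alkenes, and the decarboxylative Heck-type alkenylation of styrenes under photoredox/cobalt catalysis. No ring is closed and no stereocentre is made or touched; the E geometry follows from deprotonation of 30 in the conformer that holds the aryl and ester groups anti, and it is also the more stable isomer. The step needs intermolecular addition to outrun loss of a second CO2 from 29 (which would give the ring allyl radical) and any cyclisation: low temperature and a concentrated excess of 28 favour the bimolecular path, and within 29 the ring alkene C2=C3 is reachable only by 4-exo or 5-endo closure and the exocyclic methylene only through a 7- or 8-membered transition state. No low-valent metal is present, so the allylic C1–O bond, which Pd(0) or Ni(0) carbonylation catalysts could ionise, is left alone.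

Step 19
Reactants: 31 diacetyl caffeate
Product: 32 (1S,5S)-2,5-dimethyl-5-[(1S)-1-methyl-2-methylidenecyclopentyl]cyclohex-2-en-1-yl (E)-3-(3,4-dihydroxyphenyl)prop-2-enoate (target)
Conditions: piperidine (2.5 equiv), CH2Cl2, 0 °C, Ar; pH 5 buffer work-up
Reagents that add atoms: none
Why: Chemoselective aminolysis: aryl acetates are far better acyl donors than the hindered conjugated alkyl ester, so only the two phenol esters should be cleaved.

**Compound list**
1 | ethyl 2-oxocyclopentane-1-carboxylate | CCOC(=O)C1CCCC1=O | starting material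
2 | ethyl 2-(trifluoromethylsulfonyloxy)cyclopent-1-ene-1-carboxylate | CCOC(=O)C1=C(OS(=O)(=O)C(F)(F)F)CCC1 | intermediate
3 | ethyl 2-methylcyclopent-1-ene-1-carboxylate | CCOC(=O)C1=C(C)CCC1 | intermediate
4 | (2-methylcyclopent-1-en-1-yl)methanol | OCC1=C(C)CCC1 | intermediate
5 | 1-(bromomethyl)-2-methylcyclopent-1-ene | BrCC1=C(C)CCC1 | intermediate
6 | 2-amino-3-methylbutan-1-ol (one enantiomer of valinol; hand not drawn here or at C3 and C8a of 8–14 and F6–F9) | CC(C)C(N)CO | starting material
7 | 5-oxohexanoic acid | CC(=O)CCCC(=O)O | starting material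
8 | bicyclic lactam, angular methyl cis to isopropyl | O=C1CCCC2(C)OCC(C(C)C)N12 | intermediate
9 | 6-methyl lactam, both C6 epimers | CC1CCC2(C)OCC(C(C)C)N2C1=O | intermediate
10 | 6-methyl thiolactam, both C6 epimers | CC1CCC2(C)OCC(C(C)C)N2C1=S | intermediate
11 | ketene N,S-acetal, S-[(2-methylcyclopent-1-enyl)methyl], C5=C6 | CC1=C(CSC2=C(C)CCC3(C)OCC(C(C)C)N23)CCC1 | intermediate (not isolated)
12 | (6R,1′S) rearranged thiolactam with both quaternary carbons | C=C1CCC[C@]1(C)[C@@]2(C)CCC3(C)OCC(C(C)C)N3C2=S | intermediate
13 | S-methyl thioiminium triflate of 12 | C=C1CCC[C@]1(C)[C@@]2(C)CCC3(C)OCC(C(C)C)[N+]3=C2SC.[O-]S(=O)(=O)C(F)(F)F | intermediate (not isolated)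
14 | 5-(methylsulfanyl) N,S-acetal, C5 unassigned | C=C1CCC[C@]1(C)[C@@]2(C)CCC3(C)OCC(C(C)C)N3C2SC | intermediate (not isolated)
15 | (2R)-2-methyl-2-[(1S)-1-methyl-2-methylidenecyclopentyl]-5-oxohexanal | C=C1CCC[C@]1(C)[C@](C)(C=O)CCC(C)=O | intermediate
16 | (4S)-4-methyl-4-[(1S)-1-methyl-2-methylidenecyclopentyl]cyclohex-2-en-1-one | C=C1CCC[C@]1(C)[C@@]1(C)CCC(=O)C=C1 | intermediate
17 | lithium enolate, C1=C2 | C=C1CCC[C@]1(C)[C@@]1(C)CCC([O-])=CC1.[Li+] | intermediate (not isolated)
18 | triethylsilyl enol ether, C1=C2 | C=C1CCC[C@]1(C)[C@@]1(C)CCC(O[Si](CC)(CC)CC)=CC1 | intermediate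
19 | silyloxy epoxide, oxirane anti to the C4 methyl | C=C1CCC[C@]1(C)[C@@]1(C)CC[C@@]2(O[Si](CC)(CC)CC)O[C@H]2C1 | intermediate (not isolated)
20 | (2S,4S)-2-(triethylsilyloxy) ketone | C=C1CCC[C@]1(C)[C@@]1(C)CCC(=O)[C@@H](O[Si](CC)(CC)CC)C1 | intermediate
21 | (4S,6S) enol triflate | C=C1CCC[C@]1(C)[C@@]1(C)CC=C(OS(=O)(=O)C(F)(F)F)[C@@H](O[Si](CC)(CC)CC)C1 | intermediate
22 | triethylsilyl ether of 23 | C=C1CCC[C@]1(C)[C@@]1(C)CC=C(C)[C@@H](O[Si](CC)(CC)CC)C1 | intermediate
23 | (1S,5S)-2,5-dimethyl-5-[(1S)-1-methyl-2-methylidenecyclopentyl]cyclohex-2-en-1-ol | C=C1CCC[C@]1(C)[C@@]1(C)CC=C(C)[C@@H](O)C1 | intermediate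
24 | chlorooxoacetate of 23 | C=C1CCC[C@]1(C)[C@@]1(C)CC=C(C)[C@@H](OC(=O)C(=O)Cl)C1 | intermediate (not isolated)
25 | hemioxalic acid of 23 | C=C1CCC[C@]1(C)[C@@]1(C)CC=C(C)[C@@H](OC(=O)C(=O)O)C1 | intermediate
26 | 3,4-dihydroxybenzaldehyde | O=Cc1ccc(O)c(O)c1 | starting material
27 | dipotassium 4-ethenylbenzene-1,2-diolate | C=Cc1ccc([O-])c([O-])c1.[K+].[K+] | intermediate (not isolated)
28 | 3,4-diacetoxystyrene | C=Cc1ccc(OC(C)=O)c(OC(C)=O)c1 | intermediate
29 | alkoxycarbonyl radical from 25 | C=C1CCC[C@]1(C)[C@@]1(C)CC=C(C)[C@@H](O[C]=O)C1 | intermediate (not isolated)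
30 | benzylic cation after addition to 28 and oxidation | C=C1CCC[C@]1(C)[C@@]1(C)CC=C(C)[C@@H](OC(=O)C[CH+]c2ccc(OC(C)=O)c(OC(C)=O)c2)C1 | intermediate (not isolated)
31 | diacetyl caffeate ester | C=C1CCC[C@]1(C)[C@@]1(C)CC=C(C)[C@@H](OC(=O)/C=C/c2ccc(OC(C)=O)c(OC(C)=O)c2)C1 | intermediate
32 | target caffeate ester | C=C1CCC[C@]1(C)[C@@]1(C)CC=C(C)[C@@H](OC(=O)/C=C/c2ccc(O)c(O)c2)C1 | target

**Totals**
- Total step count: 19.
- Longest linear sequence: 15 steps (1–4, 8–16, 18, 19).

**Steps most likely to fail**

Step 18 (Proposed new method).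
- What may go wrong: radical 29 may lose a second CO2 to give the ring allyl radical before it meets the styrene. Cation 30 may be captured by carboxylate, or it may start oligomerisation of 28.
- Fallback: a polar acylation that makes the same bond by the known ester synthesis from Grignard reagents and alkyl imidazole-1-carboxylates. It sets out from alcohol 23 and aldehyde 26 and comes back at target 32.
- Alcohol 23 and 1,1′-carbonyldiimidazole in THF give the imidazole-1-carboxylate F1.
- Aldehyde 26 is silylated (TBSCl, imidazole) to 3,4-bis(tert-butyldimethylsilyloxy)benzaldehyde F2. Takai olefination (CHI3, CrCl2) then gives the (E)-alkenyl iodide F3.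
- Iodine–lithium exchange (t-BuLi, −78 °C) and MgBr2·OEt2 give the (E)-alkenylmagnesium bromide F4.
- Addition of the Grignard reagent to the imidazolide at −78 °C gives the bis-silyl caffeate F5, and Et3N·3HF then gives 32.

Step 8.
- What may go wrong: the labile tetrasubstituted allylic bromide may eliminate or alkylate at carbon instead of sulfur. The congested [3,3] shift may be slow, and leakage through a boat transition state would erode the configuration at C1′.
- Fallback: an oxygen-series Meerwein–Eschenmoser–Claisen rearrangement that needs neither bromide nor sulfur. It sets out from lactam 9 (its valinol enantiomer chosen to give F8) and alcohol 4 and comes back at keto aldehyde 15.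
- MeOTf converts 9 into the O-methyl iminium ether triflate F6.
- The sodium alkoxide of 4 adds to this salt, and methanol is lost on heating in toluene to give the ketene N,O-acetal F7.
- This acetal rearranges in the same pot to the quaternary lactam F8.
- Red-Al at low temperature gives the carbinolamine F9, and buffered hydrolysis (aq Bu4NH2PO4, EtOH) gives 15.

Step 12.
- What may go wrong: the peracid may also epoxidise the exocyclic methylene. The acid by-product may strip the silyl group, and facial selectivity may be incomplete.
- Fallback: oxygen transfer to the enolate instead of epoxidation of the enol ether. It sets out from enone 16 and comes back at ketone 20.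
- Enone 16 is reduced with L-Selectride as in step 11. Enolate 17 is then oxidised in the same flask with 2-(phenylsulfonyl)-3-phenyloxaziridine to the α-hydroxy ketone F10.
- The equatorial epimer is also the more stable one, so a minor epimer could be equilibrated with mild base. TESCl and imidazole then give 20.

**Further compounds**
F1 | step 18 | (1S,5S)-2,5-dimethyl-5-[(1S)-1-methyl-2-methylidenecyclopentyl]cyclohex-2-en-1-yl 1H-imidazole-1-carboxylate | C=C1CCC[C@]1(C)[C@@]1(C)CC=C(C)[C@@H](OC(=O)n2ccnc2)C1
F2 | step 18 | 3,4-bis(tert-butyldimethylsilyloxy)benzaldehyde | O=Cc1ccc(O[Si](C)(C)C(C)(C)C)c(O[Si](C)(C)C(C)(C)C)c1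
F3 | step 18 | (E)-1,2-bis(tert-butyldimethylsilyloxy)-4-(2-iodoethenyl)benzene | I/C=C/c1ccc(O[Si](C)(C)C(C)(C)C)c(O[Si](C)(C)C(C)(C)C)c1
F4 | step 18 | (E)-2-[3,4-bis(tert-butyldimethylsilyloxy)phenyl]ethenylmagnesium bromide | Br[Mg]/C=C/c1ccc(O[Si](C)(C)C(C)(C)C)c(O[Si](C)(C)C(C)(C)C)c1
F5 | step 18 | bis(tert-butyldimethylsilyl) caffeate ester of 23 | C=C1CCC[C@]1(C)[C@@]1(C)CC=C(C)[C@@H](OC(=O)/C=C/c2ccc(O[Si](C)(C)C(C)(C)C)c(O[Si](C)(C)C(C)(C)C)c2)C1
F6 | step 8 | O-methyl iminium ether triflate of 9 | CC1CCC2(C)OCC(C(C)C)[N+]2=C1OC.[O-]S(=O)(=O)C(F)(F)F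
F7 | step 8 | ketene N,O-acetal, O-[(2-methylcyclopent-1-enyl)methyl] | CC1=C(COC2=C(C)CCC3(C)OCC(C(C)C)N23)CCC1
F8 | step 8 | (6R,1′S) quaternary lactam | C=C1CCC[C@]1(C)[C@@]2(C)CCC3(C)OCC(C(C)C)N3C2=O
F9 | step 8 | 5-hydroxy carbinolamine of F8, C5 unassigned | C=C1CCC[C@]1(C)[C@@]2(C)CCC3(C)OCC(C(C)C)N3C2O
F10 | step 12 | (2S,4S)-2-hydroxy-4-methyl-4-[(1S)-1-methyl-2-methylidenecyclopentyl]cyclohexan-1-one | C=C1CCC[C@]1(C)[C@@]1(C)CCC(=O)[C@@H](O)C1
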